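**Plan**

1. Numbering used throughout (aromadendrane): C1 ring-fusion CH, C4 quaternary carbon, C5=C6 ring alkene, C7 the CH bearing C11(OH)Me2, C10 the CHMe. The retrosynthesis cuts, in order: the aryl OH/CHO groups (MOM ethers, ortho-lithiation/DMF); the C11–OH bond together with the C5=C6 alkene, back to a C5 tertiary cyclopropylcarbinol (C6–C7–C11 cyclopropane); the C4–C5 bond of the cyclopentane; the C4–C(benzylic) bond; and finally C4=C5 of (−)-α-gurjunene.
2. Enabling feature: on the cycloheptene, the array C5=C6–C7–C11(OH)Me2 is an opened gem-dimethylcyclopropylcarbinyl cation, so C5 can be carried as the carbonyl carbon of a bicyclo[5.1.0]octan-2-one. The quaternary C4, with its methyl and its bond to C5, is what Markovnikov H-atom transfer to a C4=CH2 alkene followed by radical attack on that ketone delivers.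
3. Forward order: the seven-membered ring with its cyclopropane comes intact from α-gurjunene (ozonolysis of C4=C5); the aryl-isopentyl unit is joined at C4; the five-membered ring is closed (C4–C5); the cyclopropane is opened to the alkene and tertiary alcohol; the arene is completed.
4. Stereochemistry: C1, C7, C10 and the cis-cyclopropane come from α-gurjunene. The benzylic centre comes from a (+)-sparteine lithiation–borylation and is transferred with retention in a Zweifel coupling. C4 is set by substrate control in the radical ring closure. The C5 carbinol configuration is erased later.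

Key step: step 9

Remark: (−)-α-gurjunene is taken as the commercial (1aR,4R,4aR,7bS) enantiomer, whose C1, C7 and C10 descriptors match the target. The secondary C5 carbinol in 14–17 is carried as an epimer mixture because C5 is re-oxidised in step 8.

**Route**

Step 1
Reactants: 1 phloroglucinol (benzene-1,3,5-triol)
Product: 2 1,3,5-tris(methoxymethoxy)benzene
Conditions: MOMCl (3.6 equiv), i-Pr2NEt, CH2Cl2, 0 °C → rt
Reagents that add atoms: chloromethyl methyl ether (MOMCl), COCCl
Why: O-alkylation of the phenols with the hard electrophile MOMCl (Williamson-type acetal formation) should give the tris-MOM ether, whose groups are base-stable, ortho-directing and acid-labile.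

Step 2
Reactants: 2 1,3,5-tris(methoxymethoxy)benzene
Product: 4 4,4,5,5-tetramethyl-2-[2,4,6-tris(methoxymethoxy)phenyl]-1,3,2-dioxaborolane, via aryllithium 3 (not isolated)
Conditions: n-BuLi, THF, 0 °C; i-PrOBpin, −78 °C → rt; aq. NH4Cl
Reagents that add atoms: 2-isopropoxy-4,4,5,5-tetramethyl-1,3,2-dioxaborolane (i-PrOBpin), CC(C)OB1OC(C)(C)C(C)(C)O1
Why: Directed ortho-metalation between two OMOM groups (all three ring CH positions are equivalent) followed by borylation of the aryllithium should give the aryl pinacol boronate.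

Step 3
Reactants: 5 3-methylbutan-1-ol
Product: 6 3-methylbutyl N,N-diisopropylcarbamate
Conditions: i-Pr2NCOCl, Et3N, CH2Cl2, reflux
Reagents that add atoms: N,N-diisopropylcarbamoyl chloride, CC(C)N(C(C)C)C(=O)Cl
Why: Carbamoylation of the primary alcohol should give the Hoppe-type carbamate needed for sparteine-mediated α-lithiation.

Step 4
Reactants: 6 3-methylbutyl N,N-diisopropylcarbamate; 4 4,4,5,5-tetramethyl-2-[2,4,6-tris(methoxymethoxy)phenyl]-1,3,2-dioxaborolane
Product: 9 4,4,5,5-tetramethyl-2-{(1S)-3-methyl-1-[2,4,6-tris(methoxymethoxy)phenyl]butyl}-1,3,2-dioxaborolane, via lithiated carbamate 7 (not isolated), via boronate complex 8 (not isolated)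
Conditions: s-BuLi, (+)-sparteine, Et2O, −78 °C; 4, −78 °C; then reflux
Reagents that add atoms: none
Why: Hoppe–Aggarwal lithiation–borylation: s-BuLi/(+)-sparteine should remove the pro-R α-hydrogen to give the configurationally stable (R)-α-lithio carbamate, which is borylated with retention and then undergoes stereoinvertive 1,2-aryl migration with loss of the carbamate, setting the benzylic centre as (S).

Step 5
Reactants: 10 (−)-α-gurjunene
Product: 12 (1S,3R,4R,7R)-4,8,8-trimethyl-3-(3-oxobutyl)bicyclo[5.1.0]octan-2-one, via ozonide 11 (not isolated)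
Conditions: O3, CH2Cl2, −78 °C; PPh3, −78 °C → rt
Reagents that add atoms: ozone, [O-][O+]=O
Why: Ozonolysis of the only alkene (tetrasubstituted C4=C5; tethered ozonide, reductive cleavage) should open the five-membered ring to the 1,5-diketone, leaving C1, C7, C10 and the cis-cyclopropane untouched; the neutral conditions avoid C1 epimerisation and aldol closure.

Step 6
Reactants: 12 (1S,3R,4R,7R)-4,8,8-trimethyl-3-(3-oxobutyl)bicyclo[5.1.0]octan-2-one
Product: 14 N'-{4-[(1S,3R,4R,7R)-2-hydroxy-4,8,8-trimethylbicyclo[5.1.0]octan-3-yl]butan-2-ylidene}-2,4,6-triisopropylbenzenesulfonohydrazide, via keto hydrazone 13 (not isolated)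
Conditions: TrisNHNH2 (1.0 equiv), THF, rt; then MeOH, NaBH4, 0 °C
Reagents that add atoms: 2,4,6-triisopropylbenzenesulfonyl hydrazide, CC(C)c1cc(C(C)C)c(S(=O)(=O)NN)c(C(C)C)c1
Why: Chemoselective hydrazone formation at the unhindered methyl ketone (the α-branched cyclopropyl ring ketone condenses far more slowly) followed by borohydride reduction of the ring ketone should mask C5 as a carbinol, which also blocks C1 epimerisation and enolate chemistry during the organolithium step.

Step 7
Reactants: 14 N'-{4-[(1S,3R,4R,7R)-2-hydroxy-4,8,8-trimethylbicyclo[5.1.0]octan-3-yl]butan-2-ylidene}-2,4,6-triisopropylbenzenesulfonohydrazide; 9 4,4,5,5-tetramethyl-2-{(1S)-3-methyl-1-[2,4,6-tris(methoxymethoxy)phenyl]butyl}-1,3,2-dioxaborolane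
Product: 17 (1S,3R,4R,7R)-4,8,8-trimethyl-3-{(4R)-6-methyl-3-methylidene-4-[2,4,6-tris(methoxymethoxy)phenyl]heptyl}bicyclo[5.1.0]octan-2-ol, via vinyllithium 15 (not isolated), via vinylboronate complex 16 (not isolated)
Conditions: n-BuLi (3.1 equiv), THF, −78 → 0 °C; 9, −78 → 0 °C; I2, −78 °C; NaOMe, MeOH, → rt
Reagents that add atoms: none
Why: The Shapiro reaction should give the less substituted 2-lithio-1-alkene (kinetic deprotonation of the CH3 group), which forms the ate complex with 9; iodine then triggers 1,2-migration of the benzylic carbon with retention, and anti-elimination (Zweifel olefination) gives the 1,1-disubstituted alkene carrying the benzylic centre, now (R) by CIP.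

Step 8
Reactants: 17 (1S,3R,4R,7R)-4,8,8-trimethyl-3-{(4R)-6-methyl-3-methylidene-4-[2,4,6-tris(methoxymethoxy)phenyl]heptyl}bicyclo[5.1.0]octan-2-ol
Product: 18 (1S,3R,4R,7R)-4,8,8-trimethyl-3-{(4R)-6-methyl-3-methylidene-4-[2,4,6-tris(methoxymethoxy)phenyl]heptyl}bicyclo[5.1.0]octan-2-one
Conditions: Dess–Martin periodinane, NaHCO3, CH2Cl2, 0 °C → rt
Reagents that add atoms: none
Why: Buffered Dess–Martin oxidation should return the cyclopropyl ketone without epimerising C1 or touching the alkene, the MOM ethers or the cyclopropane.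

Step 9
Reactants: 18 (1S,3R,4R,7R)-4,8,8-trimethyl-3-{(4R)-6-methyl-3-methylidene-4-[2,4,6-tris(methoxymethoxy)phenyl]heptyl}bicyclo[5.1.0]octan-2-one
Product: 19 (1aR,4R,4aR,7R,7aS,7bS)-1,1,4,7-tetramethyl-7-{(1R)-3-methyl-1-[2,4,6-tris(methoxymethoxy)phenyl]butyl}decahydro-1H-cyclopropa[e]azulen-7a-ol
Conditions: Fe(acac)3 (1 equiv), PhSiH3 (2.5 equiv), EtOH, 60 °C
Reagents that add atoms: none
Why: An iron hydride formed from Fe(acac)3/PhSiH3 should transfer H• to the terminal CH2 of the 1,1-disubstituted alkene (Markovnikov MHAT), creating the C4 methyl together with a tertiary C4 radical that adds to the C5 ketone; the resulting alkoxy radical is reduced by Fe(II) and protonated by ethanol. The closest known reaction type is the iron-hydride HAT-initiated reductive cyclisation of alkene-tethered ketones to cis-fused bicyclic tertiary alcohols. The cyclopentane closes in the 5-exo-trig mode onto the carbonyl carbon, the three-atom C1–C2–C3 tether delivering the radical to the carbonyl face syn to the side chain, which gives the cis ring fusion (OH cis to H-1). The new quaternary centre C4 is under substrate control: in the cis-fused transition state the large CH(Ar)(i-Bu) group of the planar radical should turn away from C6 and the seven-membered ring, onto the face of H-1 and the forming alkoxide, leaving the methyl towards the ring, which is the (R) configuration of the target; the C5 carbinol configuration does not matter because C5 becomes sp2 in step 11. The step needs radical addition to a hindered carbonyl to win over premature reduction of the radical, which intramolecularity and the absence of a good H-atom donor other than the metal hydride should favour; the cyclopropane is safe because no radical is placed on the carbon next to it (the C5–O• intermediate cannot open it).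

Step 10
Reactants: 19 (1aR,4R,4aR,7R,7aS,7bS)-1,1,4,7-tetramethyl-7-{(1R)-3-methyl-1-[2,4,6-tris(methoxymethoxy)phenyl]butyl}decahydro-1H-cyclopropa[e]azulen-7a-ol
Product: 21 5-{(1R)-1-[(1aR,4R,4aR,7R,7aS,7bS)-7a-hydroxy-1,1,4,7-tetramethyldecahydro-1H-cyclopropa[e]azulen-7-yl]-3-methylbutyl}-2,4,6-tris(methoxymethoxy)benzene-1,3-dicarbaldehyde, via amino alkoxide 20 (not isolated)
Conditions: n-BuLi (2.2 equiv), TMEDA, THF, 0 °C; DMF (1.1 equiv), −78 → 0 °C; n-BuLi (1.3 equiv), 0 °C; DMF, −78 °C → rt; aq. NH4Cl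
Reagents that add atoms: N,N-dimethylformamide (DMF), CN(C)C=O
Why: Directed ortho-metalation at a ring CH flanked by two OMOM groups and DMF quench, repeated in the same flask while the first formyl group is held as its lithium α-amino alkoxide (in situ protection), should install both aldehydes; the tertiary carbinol is protected as its lithium alkoxide and the base leaves the cyclopropylcarbinol intact.

Step 11
Reactants: 21 5-{(1R)-1-[(1aR,4R,4aR,7R,7aS,7bS)-7a-hydroxy-1,1,4,7-tetramethyldecahydro-1H-cyclopropa[e]azulen-7-yl]-3-methylbutyl}-2,4,6-tris(methoxymethoxy)benzene-1,3-dicarbaldehyde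
Product: 23 (−)-macrocarpal D, 5-{(1R)-1-[(1R,3aR,4R,7R)-7-(2-hydroxypropan-2-yl)-1,4-dimethyl-1,2,3,3a,4,5,6,7-octahydroazulen-1-yl]-3-methylbutyl}-2,4,6-trihydroxybenzene-1,3-dicarbaldehyde, via tris-MOM macrocarpal D 22 (not isolated)
Conditions: 0.5 M aq. H2SO4, THF, 0 °C → rt; then 45 °C
Reagents that add atoms: water, O
Why: Acid should ionise the tertiary cyclopropylcarbinol, and the C5 cyclopropylcarbinyl cation should open by cleavage of the external C6–C11 bond to the tertiary homoallyl cation, which water captures at C11 (cyclopropylcarbinyl–homoallyl, Julia-type rearrangement), giving the C5=C6 alkene and the tertiary alcohol with C1, C4, C7 and C10 untouched; continued acid hydrolysis then removes the three MOM acetals.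

**Compound list**

1 | phloroglucinol | Oc1cc(O)cc(O)c1 | starting material
2 | 1,3,5-tris(methoxymethoxy)benzene | COCOc1cc(OCOC)cc(OCOC)c1 | intermediate
3 | [2,4,6-tris(methoxymethoxy)phenyl]lithium | [Li]c1c(OCOC)cc(OCOC)cc1OCOC | intermediate
4 | 4,4,5,5-tetramethyl-2-[2,4,6-tris(methoxymethoxy)phenyl]-1,3,2-dioxaborolane | COCOc1cc(OCOC)c(B2OC(C)(C)C(C)(C)O2)c(OCOC)c1 | intermediate
5 | 3-methylbutan-1-ol | CC(C)CCO | starting material
6 | 3-methylbutyl N,N-diisopropylcarbamate | CC(C)CCOC(=O)N(C(C)C)C(C)C | intermediate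
7 | [(1R)-1-lithio-3-methylbutyl] N,N-diisopropylcarbamate (sparteine complex) | CC(C)C[C@@H]([Li])OC(=O)N(C(C)C)C(C)C | intermediate
8 | lithium boronate (ate) complex from 7 and 4, (1R) at the carbamate-bearing carbon | CC(C)C[C@H](OC(=O)N(C(C)C)C(C)C)[B-]1(c2c(OCOC)cc(OCOC)cc2OCOC)OC(C)(C)C(C)(C)O1.[Li+] | intermediate
9 | 4,4,5,5-tetramethyl-2-{(1S)-3-methyl-1-[2,4,6-tris(methoxymethoxy)phenyl]butyl}-1,3,2-dioxaborolane | CC(C)C[C@@H](c1c(OCOC)cc(OCOC)cc1OCOC)B1OC(C)(C)C(C)(C)O1 | intermediate
10 | (−)-α-gurjunene, (1aR,4R,4aR,7bS)-1,1,4,7-tetramethyl-1a,2,3,4,4a,5,6,7b-octahydro-1H-cyclopropa[e]azulene | CC1=C2[C@@H]3C(C)(C)[C@@H]3CC[C@@H](C)[C@H]2CC1 | starting material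
11 | 4,5-ozonide of α-gurjunene (1,2,4-trioxolane spanning C4 and C5; acetal carbons unassigned) | CC12CC[C@@H]3[C@H](C)CC[C@H]4C(C)(C)[C@H]4C3(OO1)O2 | intermediate
12 | (1S,3R,4R,7R)-4,8,8-trimethyl-3-(3-oxobutyl)bicyclo[5.1.0]octan-2-one | CC(=O)CC[C@@H]1[C@H](C)CC[C@H]2C(C)(C)[C@H]2C1=O | intermediate
13 | mono-(2,4,6-triisopropylbenzenesulfonyl)hydrazone of 12 at the methyl ketone | CC(=NNS(=O)(=O)c1c(C(C)C)cc(C(C)C)cc1C(C)C)CC[C@@H]1[C@H](C)CC[C@H]2C(C)(C)[C@H]2C1=O | intermediate
14 | N'-{4-[(1S,3R,4R,7R)-2-hydroxy-4,8,8-trimethylbicyclo[5.1.0]octan-3-yl]butan-2-ylidene}-2,4,6-triisopropylbenzenesulfonohydrazide (C2 carbinol epimers) | CC(=NNS(=O)(=O)c1c(C(C)C)cc(C(C)C)cc1C(C)C)CC[C@@H]1[C@H](C)CC[C@H]2C(C)(C)[C@H]2C1O | intermediate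
15 | 2-lithio-1-alkene lithium alkoxide from Shapiro reaction of 14 | [Li]C(=C)CC[C@@H]1[C@H](C)CC[C@H]2C(C)(C)[C@H]2C1O[Li] | intermediate
16 | lithium vinylboronate (ate) complex from 15 and 9 | CC(C)C[C@@H](c1c(OCOC)cc(OCOC)cc1OCOC)[B-]1(C(=C)CC[C@@H]2[C@H](C)CC[C@H]3C(C)(C)[C@H]3C2O[Li])OC(C)(C)C(C)(C)O1.[Li+] | intermediate
17 | (1S,3R,4R,7R)-4,8,8-trimethyl-3-{(4R)-6-methyl-3-methylidene-4-[2,4,6-tris(methoxymethoxy)phenyl]heptyl}bicyclo[5.1.0]octan-2-ol (C2 carbinol epimers) | CC(C)C[C@@H](c1c(OCOC)cc(OCOC)cc1OCOC)C(=C)CC[C@@H]1[C@H](C)CC[C@H]2C(C)(C)[C@H]2C1O | intermediate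
18 | (1S,3R,4R,7R)-4,8,8-trimethyl-3-{(4R)-6-methyl-3-methylidene-4-[2,4,6-tris(methoxymethoxy)phenyl]heptyl}bicyclo[5.1.0]octan-2-one | CC(C)C[C@@H](c1c(OCOC)cc(OCOC)cc1OCOC)C(=C)CC[C@@H]1[C@H](C)CC[C@H]2C(C)(C)[C@H]2C1=O | intermediate
19 | (1aR,4R,4aR,7R,7aS,7bS)-1,1,4,7-tetramethyl-7-{(1R)-3-methyl-1-[2,4,6-tris(methoxymethoxy)phenyl]butyl}decahydro-1H-cyclopropa[e]azulen-7a-ol | CC(C)C[C@@H](c1c(OCOC)cc(OCOC)cc1OCOC)[C@@]1(C)CC[C@H]2[C@]1(O)[C@@H]1C(C)(C)[C@@H]1CC[C@H]2C | intermediate
20 | dilithium salt of the mono-formyl adduct of 19 (aryl α-dimethylamino alkoxide, tertiary alkoxide) | CC(C)C[C@@H](c1c(OCOC)cc(OCOC)c(C(O[Li])N(C)C)c1OCOC)[C@@]1(C)CC[C@H]2[C@]1(O[Li])[C@@H]1C(C)(C)[C@@H]1CC[C@H]2C | intermediate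
21 | 5-{(1R)-1-[(1aR,4R,4aR,7R,7aS,7bS)-7a-hydroxy-1,1,4,7-tetramethyldecahydro-1H-cyclopropa[e]azulen-7-yl]-3-methylbutyl}-2,4,6-tris(methoxymethoxy)benzene-1,3-dicarbaldehyde | CC(C)C[C@@H](c1c(OCOC)c(C=O)c(OCOC)c(C=O)c1OCOC)[C@@]1(C)CC[C@H]2[C@]1(O)[C@@H]1C(C)(C)[C@@H]1CC[C@H]2C | intermediate
22 | tris-O-methoxymethyl macrocarpal D | CC(C)C[C@@H](c1c(OCOC)c(C=O)c(OCOC)c(C=O)c1OCOC)[C@@]1(C)CC[C@H]2C1=C[C@H](C(C)(C)O)CC[C@H]2C | intermediate
23 | (−)-macrocarpal D | CC(C)C[C@@H](c1c(O)c(C=O)c(O)c(C=O)c1O)[C@@]1(C)CC[C@H]2C1=C[C@H](C(C)(C)O)CC[C@H]2C | target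

**Totals**

Total step count: 11. Longest linear sequence: 8 steps (steps 1, 2, 4, 7, 8, 9, 10, 11 from phloroglucinol; 7 steps from α-gurjunene).

**Steps most likely to fail**

Step 9 (radical ring closure). The tertiary C4 radical may be reduced by a second hydrogen-atom transfer before it reaches the crowded carbonyl carbon, which gives net hydrogenation of the alkene. It may also attack through its other face, which erodes the C4 configuration. The fallback generates the same radical without a hydride source and on a titanium-bound ketone. Ketone 18 is epoxidised at the 1,1-disubstituted alkene (DMDO, acetone, 0 °C) to the keto epoxide F1. Cp2TiCl (Cp2TiCl2, Zn, THF, rt) opens the epoxide homolytically to the β-titanoxy tertiary radical, which closes onto the ketone (titanocene(III) epoxide–carbonyl reductive cyclisation) to give the diol F2. The primary neopentyl alcohol of F2 is converted selectively into the thiocarbonyl imidazolide F3 (1,1'-thiocarbonyldiimidazole, DMAP, CH2Cl2), and Barton–McCombie reduction (Bu3SnH, AIBN, toluene, 110 °C) turns the CH2O group into the methyl group, which returns the route to 19.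

Step 7 (Shapiro–Zweifel union). Formation of the vinyllithium from the trianion may be incomplete, the vinyllithium may be protonated, ate-complex formation with the hindered benzylic boronic ester may be slow, and iodine may attack the electron-rich ring. The fallback separates the two events and uses palladium for the C–C bond. Hydrazone 14 is taken through the Shapiro reaction and the vinyllithium is quenched with iodine to give the vinyl iodide F4, which is isolated. F4 is then coupled with boronic ester 9 under stereoretentive Suzuki–Miyaura conditions for secondary benzylic boronic esters (Pd2(dba)3, PPh3, Ag2O, K2CO3, DME, 85 °C) to reach 17.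

Step 11 (one-flask rearrangement and deprotection). The C5 cation may lose H-1 to give a C1=C5 alkene, whose re-protonation would scramble C1. The C11 cation may eliminate instead of taking up water. Once the phenols are free, prolonged acid may drive attack of an ortho hydroxyl on C5 (chroman formation). The fallback moves the rearrangement ahead of the formylation and removes the MOM groups without protic acid. Carbinol 19 is rearranged under buffered conditions that leave the MOM ethers intact (PPTS or 0.05 M HClO4, aq. acetone, 0 °C) to the homoallylic alcohol F5. F5 is bis-formylated as in step 10 to give 22, now isolated. The aryl MOM ethers of 22 are then cleaved with TMSOTf/2,2'-bipyridyl (CH2Cl2, 0 °C; then H2O, which also releases the transiently silylated tertiary alcohol) to give 23.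

**Further compounds**

F1 | step 9 | (1S,3R,4R,7R)-4,8,8-trimethyl-3-{2-[2-{(1S)-3-methyl-1-[2,4,6-tris(methoxymethoxy)phenyl]butyl}oxiran-2-yl]ethyl}bicyclo[5.1.0]octan-2-one (epoxide epimers) | CC(C)C[C@@H](c1c(OCOC)cc(OCOC)cc1OCOC)C1(CO1)CC[C@@H]1[C@H](C)CC[C@H]2C(C)(C)[C@H]2C1=O
F2 | step 9 | (1aR,4R,4aR,7R,7aS,7bS)-7-(hydroxymethyl)-1,1,4-trimethyl-7-{(1R)-3-methyl-1-[2,4,6-tris(methoxymethoxy)phenyl]butyl}decahydro-1H-cyclopropa[e]azulen-7a-ol | CC(C)C[C@@H](c1c(OCOC)cc(OCOC)cc1OCOC)[C@@]1(CO)CC[C@H]2[C@]1(O)[C@@H]1C(C)(C)[C@@H]1CC[C@H]2C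
F3 | step 9 | O-primary 1H-imidazole-1-carbothioate of F2 | CC(C)C[C@@H](c1c(OCOC)cc(OCOC)cc1OCOC)[C@@]1(COC(=S)n3ccnc3)CC[C@H]2[C@]1(O)[C@@H]1C(C)(C)[C@@H]1CC[C@H]2C
F4 | step 7 | (1S,3R,4R,7R)-3-(3-iodobut-3-en-1-yl)-4,8,8-trimethylbicyclo[5.1.0]octan-2-ol (C2 carbinol epimers) | IC(=C)CC[C@@H]1[C@H](C)CC[C@H]2C(C)(C)[C@H]2C1O
F5 | step 11 | 2-[(3R,5R,8R,8aR)-3,8-dimethyl-3-{(1R)-3-methyl-1-[2,4,6-tris(methoxymethoxy)phenyl]butyl}-1,2,3,5,6,7,8,8a-octahydroazulen-5-yl]propan-2-ol | CC(C)C[C@@H](c1c(OCOC)cc(OCOC)cc1OCOC)[C@@]1(C)CC[C@H]2C1=C[C@H](C(C)(C)O)CC[C@H]2C
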